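## The problem

The target **30** is a germacranolide: a ten-membered carbocycle (C1–C10, germacrane numbering, C14 on C10, C15 on C4) fused trans across C6–C7 to an α-methylene-γ-butyrolactone (O on C6, C11 on C7, C12 carbonyl, C13 methylene). The ring carries a Z C4=C5 olefin, a cis 1,10-epoxide (C2 and C9 on the same side), a free 3-hydroxyl and an 8-isobutyrate. The six stereocentres are 1R,3S,6S,7S,8R,10S, as encoded in the SMILES. A ten-membered ring with these groups will stand little chemistry once formed, so the ring should close last on a chain that already holds lactone, epoxide and ester. Of the stereocentres, C6 can control C7 through the five-membered ring, C7 and C8 can be set together in one C–C bond formation, and the C8 hydroxyl can steer epoxidation of a Z C1=C10 olefin; C3 is remote from all of these and only C6 needs an outside source of chirality. The fragile groups are the methylene lactone (Michael acceptor), the trisubstituted epoxide (acid), the esters (hydrides, organolithiums), the free 8-hydroxyl (it is γ to the C12 carbonyl and can translactonise under base) and a C3 aldehyde that is β,γ to the epoxide. The feature that opens the structure is that C3 is an allylic carbinol bonded to the methyl-bearing sp2 carbon C4 of the Z olefin; this is the retron of an alkenyl-metal addition to an aldehyde, and the Z geometry can be stored beforehand in a 2-iodoalkene.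

## Retrosynthesis

**C3–C4.** Cutting this bond turns **30** into the open-chain iodo-aldehyde **28**, with C4 as a (Z)-alkenyl iodide and C3 as an aldehyde. Against cuts at C2–C3 or C5–C6, this one creates the allylic alcohol directly, uses a non-basic chromium reagent that ignores esters and epoxides, and leaves nothing to do after ring closure. The forward reaction must close a ten-membered ring, keep the olefin geometry and choose one aldehyde face.

**Oxidation level at C3.** Aldehyde **28** is β,γ to the epoxide and should exist only briefly, so it is taken back to alcohol **27** and that to the 4-methoxybenzyl ether **26**. The ether comes off oxidatively at neutral pH, which the epoxide, the methylene lactone and the alkenyl iodide all tolerate.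

**C8–O acyl bond and the epoxide.** Ester **26** comes from epoxy alcohol **24** and isobutyric anhydride **25**. Before it is acylated, the C8 hydroxyl is used once: it is homoallylic to the Z C1=C10 olefin of **23** and can deliver the oxygen to one face, setting C1 and C10 together. Epoxidising before acylation needs no reagent chirality and leaves the electron-poor olefins alone.

**C7–C8.** Hydroxy lactone **23** is cut into bromomethyl butenolide **10** and the β,γ-unsaturated aldehyde **21**. The allyl metal from **10** is locked in one geometry by its ring and has one face blocked by the C6 substituent, so a chair transition state fixes C7 and C8 in one step. The same step shifts the double bond into the exocyclic methylene, keeps the lactone on O6 and frees the C8 hydroxyl needed next. A cut at C6–C7 would need an open-chain allyl metal carrying the C8 stereocentre with uncertain 1,2-induction; a cut at C8–C9 would need an α-selective Z-allyl metal. The precursors are an achiral seven-carbon chain and a five-membered lactone with one stereocentre.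

**Butenolide 10.** Ring-closing metathesis of acrylate **9** forms C7=C11; **9** is the ester of dienol **7** with the commercial acid **8**. Alcohol **7** is the slow-reacting enantiomer of racemate **6**, made from enal **4** and vinylmagnesium bromide **5**. Enal **4** comes by way of alcohol **3** from but-2-yn-1-ol **1**, whose trans-hydroalumination–iodination installs the Z iodide needed in the last step. The alkenyl iodide therefore travels the whole route and no olefination is needed next to the lactone.

**Aldehyde 21.** Oxidation of homoallylic alcohol **20** gives **21**. Alcohol **20** arises from alkenyl iodide **17** by iodine–lithium exchange and opening of oxirane **18**. Iodide **17** is made from aldehyde **12** (from alcohol **11**) and phosphonium salt **13** by Z-selective iodoethylidenation. This delivers C1–C3, C10, C14 and the Z geometry in one operation; a four-carbon Z-alkenedioic building block would lack C3 and force two allylic termini to be told apart.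

## Roads not taken

**Alternative 1:** The cut is C2–C3 together with O–C1. The nitrile oxide from oxime **A2** (NaOCl) adds across the vinyl group on the C10 carbinol and gives isoxazoline **A1**.
- Merits: two bonds and the ring form in one metal-free step, with the usual regiochemistry (oxygen to the substituted carbon), and no labile epoxy aldehyde is needed.
- Weak points: **A1** is far from the target. C3 arrives at the ketone level, so its configuration is still open. N–O cleavage needs reducing conditions next to a conjugated C4=C5 bond. The C1/C10 diol must become the cis epoxide by activating a hydroxyl that sits β to the new ketone, which invites elimination. The methylene at C11 must be added last by enolate chemistry. The face of addition at C1 is uncontrolled.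
- Comparison: this road is better in avoiding the epoxy aldehyde **28** and stoichiometric chromium. The chosen plan sets against that no steps after closure and five of six stereocentres secured before it.

**Alternative 2:** The cut is C3–O and C6–O. Singlet oxygen adds across the (3Z,5Z)-diene **A4** and gives endoperoxide **A3** with the Z C4=C5 olefin.
- Merits: C3 and C6 are oxygenated in one suprafacial step, so their relative configuration is tied together; this is better than the conformational control of C3 in the chosen plan.
- Weak points: the ten-membered ring with a cis,cis-diene must already exist, so ring closure is only postponed. The ene reaction at the C15 methyl and C2 hydrogens competes. The face of attack depends on ring conformation. The peroxide must be reduced beside an epoxide. **A3** still lacks the methylene, which would need enolate chemistry at the end.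
- Comparison: the chosen plan cannot match the coupled C3/C6 control, but it closes the ring itself and ends at the target.

Key step: step 16

Remark on the chemistry: the CrCl2 used in step 11 is taken to be free of nickel, so that only the allylic bromide is metalated there.

## Steps

Step 1
Reactants: 1 but-2-yn-1-ol
Product: 3 (2Z)-3-iodobut-2-en-1-ol, via sodium alkenylalanate 2 (not isolated)
Conditions: NaAlH2(OCH2CH2OMe)2, THF, 0 °C to rt; then I2, −78 °C
Reagents that add atoms: iodine, II
Why: Hydroxyl-directed trans-hydroalumination of the propargylic alcohol puts aluminium on the distal carbon in the cyclic alanate 2; iodinolysis with retention should give the Z iodide, iodine cis to the CH2OH group.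

Step 2
Reactants: 3 (2Z)-3-iodobut-2-en-1-ol
Product: 4 (2Z)-3-iodobut-2-enal
Conditions: MnO2, CH2Cl2, rt
Reagents that add atoms: none
Why: Neutral allylic oxidation with MnO2 leaves the alkenyl iodide untouched; the enal is used at once so that the Z geometry does not drift.

Step 3
Reactants: 4 (2Z)-3-iodobut-2-enal; 5 vinylmagnesium bromide
Product: 6 rac-(4Z)-5-iodohexa-1,4-dien-3-ol
Conditions: THF, −78 °C; aq. NH4Cl
Reagents that add atoms: none
Why: Grignard 1,2-addition to the enal at low temperature should outrun conjugate addition–elimination and halogen–metal exchange; the carbinol is formed racemic.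

Step 4
Reactants: 6 rac-(4Z)-5-iodohexa-1,4-dien-3-ol
Product: 7 (3R,4Z)-5-iodohexa-1,4-dien-3-ol
Conditions: Ti(OiPr)4, D-(−)-diisopropyl tartrate, t-BuOOH (0.6 equiv), 4 Å molecular sieves, CH2Cl2, −20 °C
Reagents that add atoms: none
Why: Sharpless kinetic resolution: with the D-tartrate the S enantiomer is the matched one for epoxidation of its vinyl group and is consumed as the erythro epoxy alcohol, so the R alcohol should be recovered; the Z-iodoalkene is too hindered and electron-poor to react.

Step 5
Reactants: 7 (3R,4Z)-5-iodohexa-1,4-dien-3-ol; 8 2-(bromomethyl)prop-2-enoic acid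
Product: 9 (3R,4Z)-5-iodohexa-1,4-dien-3-yl 2-(bromomethyl)prop-2-enoate
Conditions: DCC, DMAP (5 mol%), CH2Cl2, 0 °C
Reagents that add atoms: none
Why: Steglich esterification; low temperature and little DMAP limit attack of the amine on the allylic bromide, and the carbinol stereocentre is not touched.

Step 6
Reactants: 9 (3R,4Z)-5-iodohexa-1,4-dien-3-yl 2-(bromomethyl)prop-2-enoate
Product: 10 (5R)-3-(bromomethyl)-5-[(1Z)-2-iodoprop-1-en-1-yl]furan-2(5H)-one
Conditions: second-generation Grubbs catalyst RuCl2(=CHPh)(H2IMes)(PCy3) (5 mol%), CH2Cl2 (5 mM), 40 °C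
Reagents that add atoms: none
Why: Ring-closing metathesis between the terminal vinyl group and the acrylate closes the butenolide (C7=C11) with loss of ethylene; the trisubstituted iodoalkene and the allylic bromide are spectators, and the neutral medium keeps the acidic γ-hydrogen and its stereocentre intact.

Step 7
Reactants: 11 3-[(4-methoxybenzyl)oxy]propan-1-ol
Product: 12 3-[(4-methoxybenzyl)oxy]propanal
Conditions: TEMPO (10 mol%), PhI(OAc)2, CH2Cl2, rt
Reagents that add atoms: none
Why: Oxoammonium oxidation stops at the aldehyde and is not basic, so the β-alkoxy aldehyde does not eliminate.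

Step 8
Reactants: 12 3-[(4-methoxybenzyl)oxy]propanal; 13 ethyltriphenylphosphonium bromide
Product: 17 1-({[(3Z)-4-iodopent-3-en-1-yl]oxy}methyl)-4-methoxybenzene, via ethylidenetriphenylphosphorane 14 (not isolated), via (1-iodoethyl)triphenylphosphonium iodide 15 (not isolated), via (1-iodoethylidene)triphenylphosphorane 16 (not isolated)
Conditions: n-BuLi, THF, 0 °C; I2, −78 °C; NaN(SiMe3)2, −78 to −20 °C; then 12, −78 °C to rt
Reagents that add atoms: iodine, II
Why: Stork–Zhao-type iodoethylidenation: the unstabilised iodo ylide 16 reacts under kinetic control and should give the Z 2-iodoalkene, iodine cis to the chain, which fixes the later C1=C10 geometry.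

Step 9
Reactants: 17 1-({[(3Z)-4-iodopent-3-en-1-yl]oxy}methyl)-4-methoxybenzene; 18 oxirane
Product: 20 (3Z)-6-[(4-methoxybenzyl)oxy]-3-methylhex-3-en-1-ol, via alkenyllithium 19 (not isolated)
Conditions: t-BuLi (2.1 equiv), Et2O, −78 °C; then 18, −78 to 0 °C
Reagents that add atoms: none
Why: Iodine–lithium exchange proceeds with retention and the alkenyllithium 19 is configurationally stable at −78 °C; opening of oxirane adds C8 and C9 and gives the Z homoallylic alcohol.

Step 10
Reactants: 20 (3Z)-6-[(4-methoxybenzyl)oxy]-3-methylhex-3-en-1-ol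
Product: 21 (3Z)-6-[(4-methoxybenzyl)oxy]-3-methylhex-3-enal
Conditions: Dess–Martin periodinane, NaHCO3, CH2Cl2, 0 °C; used crude
Reagents that add atoms: none
Why: Buffered Dess–Martin oxidation gives the β,γ-unsaturated aldehyde without moving the olefin into conjugation; the aldehyde is not stored.

Step 11
Reactants: 10 (5R)-3-(bromomethyl)-5-[(1Z)-2-iodoprop-1-en-1-yl]furan-2(5H)-one; 21 (3Z)-6-[(4-methoxybenzyl)oxy]-3-methylhex-3-enal
Product: 23 (4S,5R)-4-{(1R,3Z)-1-hydroxy-6-[(4-methoxybenzyl)oxy]-3-methylhex-3-en-1-yl}-5-[(1Z)-2-iodoprop-1-en-1-yl]-3-methylideneoxolan-2-one, via allylchromium 22 (not isolated)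
Conditions: CrCl2 (3 equiv), THF, 0 °C to rt; aq. NH4Cl
Reagents that add atoms: none
Why: Nozaki–Hiyama allylation (chromium Barbier reaction): divalent chromium metalates only the allylic bromide, and allylchromium 22 attacks the aldehyde through its ring carbon C7 in a closed chair transition state, which moves the double bond into the exocyclic methylene. The ring locks the allyl unit in the E-type geometry and the aldehyde chain sits equatorial, which should give the 7S,8R pair, while approach anti to the C6 iodopropenyl group gives the trans lactone. The reagent is not basic, so the aldehyde should not isomerise and C6 should not epimerise.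

Step 12
Reactants: 23 (4S,5R)-4-{(1R,3Z)-1-hydroxy-6-[(4-methoxybenzyl)oxy]-3-methylhex-3-en-1-yl}-5-[(1Z)-2-iodoprop-1-en-1-yl]-3-methylideneoxolan-2-one
Product: 24 (4S,5R)-4-{(1R)-1-hydroxy-2-[(2S,3R)-3-{2-[(4-methoxybenzyl)oxy]ethyl}-2-methyloxiran-2-yl]ethyl}-5-[(1Z)-2-iodoprop-1-en-1-yl]-3-methylideneoxolan-2-one
Conditions: VO(acac)2 (5 mol%), t-BuOOH, CH2Cl2, 0 °C to rt
Reagents that add atoms: tert-butyl hydroperoxide, CC(C)(C)OO
Why: Hydroxyl-directed epoxidation of a homoallylic alcohol: in the chair-like vanadium alkoxide–peroxide transition state the C7 residue is equatorial, the Z olefin forces the C14 methyl pseudo-axial and the allylic hydrogen into the olefin plane, and oxygen should go to the face that gives the 1R,10S cis epoxide. The methylene lactone and the iodoalkene are electron-poor and should not react.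

Step 13
Reactants: 24 (4S,5R)-4-{(1R)-1-hydroxy-2-[(2S,3R)-3-{2-[(4-methoxybenzyl)oxy]ethyl}-2-methyloxiran-2-yl]ethyl}-5-[(1Z)-2-iodoprop-1-en-1-yl]-3-methylideneoxolan-2-one; 25 2-methylpropanoic anhydride
Product: 26 (1R)-1-{(2R,3S)-2-[(1Z)-2-iodoprop-1-en-1-yl]-4-methylidene-5-oxooxolan-3-yl}-2-[(2S,3R)-3-{2-[(4-methoxybenzyl)oxy]ethyl}-2-methyloxiran-2-yl]ethyl 2-methylpropanoate
Conditions: DMAP (10 mol%), Et3N, CH2Cl2, 0 °C
Reagents that add atoms: none
Why: DMAP-catalysed acylation of the secondary alcohol; the weak base and low temperature are chosen so that acylation outruns migration of the lactone to O8.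

Step 14
Reactants: 26 (1R)-1-{(2R,3S)-2-[(1Z)-2-iodoprop-1-en-1-yl]-4-methylidene-5-oxooxolan-3-yl}-2-[(2S,3R)-3-{2-[(4-methoxybenzyl)oxy]ethyl}-2-methyloxiran-2-yl]ethyl 2-methylpropanoate
Product: 27 (1R)-2-[(2S,3R)-3-(2-hydroxyethyl)-2-methyloxiran-2-yl]-1-{(2R,3S)-2-[(1Z)-2-iodoprop-1-en-1-yl]-4-methylidene-5-oxooxolan-3-yl}ethyl 2-methylpropanoate
Conditions: DDQ, CH2Cl2/pH 7 phosphate buffer, 0 °C
Reagents that add atoms: none
Why: Oxidative cleavage of the 4-methoxybenzyl ether by DDQ at neutral pH; epoxide, esters, methylene lactone and alkenyl iodide are inert to the quinone.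

Step 15
Reactants: 27 (1R)-2-[(2S,3R)-3-(2-hydroxyethyl)-2-methyloxiran-2-yl]-1-{(2R,3S)-2-[(1Z)-2-iodoprop-1-en-1-yl]-4-methylidene-5-oxooxolan-3-yl}ethyl 2-methylpropanoate
Product: 28 (1R)-1-{(2R,3S)-2-[(1Z)-2-iodoprop-1-en-1-yl]-4-methylidene-5-oxooxolan-3-yl}-2-[(2S,3R)-2-methyl-3-(2-oxoethyl)oxiran-2-yl]ethyl 2-methylpropanoate
Conditions: Dess–Martin periodinane, NaHCO3, CH2Cl2, 0 °C; used at once
Reagents that add atoms: none
Why: Buffered Dess–Martin oxidation of the primary alcohol; the β,γ-epoxy aldehyde is kept away from acid, base and silica because either would open the epoxide by β-elimination.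

Step 16
Reactants: 28 (1R)-1-{(2R,3S)-2-[(1Z)-2-iodoprop-1-en-1-yl]-4-methylidene-5-oxooxolan-3-yl}-2-[(2S,3R)-2-methyl-3-(2-oxoethyl)oxiran-2-yl]ethyl 2-methylpropanoate
Product: 30 (1R,3S,4Z,6S,7S,8R,10S)-1,10-epoxy-3-hydroxy-8-(2-methylpropanoyloxy)germacra-4,11(13)-dien-12,6-olide, via alkenylchromium 29 (not isolated)
Conditions: CrCl2 (10 equiv), NiCl2 (0.1 equiv), degassed DMSO, 3 mM, rt, slow addition of 28
Reagents that add atoms: none
Why: Nozaki–Hiyama–Kishi reaction: NiCl2 is reduced by CrCl2 to zerovalent nickel, which inserts into the C4–I bond with retention and hands the alkenyl group to trivalent chromium, giving alkenylchromium 29 and returning divalent nickel to the cycle. Alkenylchromium 29 adds to the C3 aldehyde, forming C3–C4, and work-up frees the alcohol. The closest known reaction type is the macrocyclisation of 2-iodoalk-2-enes onto aldehydes to give cyclic allylic alcohols. The ten-membered carbocycle closes in a 10-exo-trig addition: C3 and C4 both become ring atoms and the carbonyl oxygen stays outside. The new stereocentre C3 is under substrate control only: the trans lactone, the cis epoxide and the Z olefin fold the chain, and addition through the conformer with the carbonyl oxygen turned outward is expected to favour one face, though its sense cannot be guaranteed. The step needs chemoselectivity, which the non-basic, aldehyde-selective chromium reagent should provide toward lactone, isobutyrate, epoxide and methylene lactone. It needs ring closure over oligomerisation, which high dilution and slow addition serve. It also needs the Z geometry, which is fixed in the iodide and carried through nickel and chromium with retention.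

## Compound list

1 | but-2-yn-1-ol | CC#CCO | starting material
2 | sodium 2,2-bis(2-methoxyethoxy)-3-methyl-2,5-dihydro-1,2-oxaaluminol-2-uide (cyclic alkenylalanate) | CC1=CCO[Al-]1(OCCOC)OCCOC.[Na+] | intermediate (not isolated)
3 | (2Z)-3-iodobut-2-en-1-ol | C/C(I)=C/CO | intermediate
4 | (2Z)-3-iodobut-2-enal | C/C(I)=C/C=O | intermediate
5 | vinylmagnesium bromide | C=C[Mg]Br | starting material
6 | rac-(4Z)-5-iodohexa-1,4-dien-3-ol (racemic at C3) | C=CC(O)/C=C(/C)I | intermediate
7 | (3R,4Z)-5-iodohexa-1,4-dien-3-ol | O[C@@H](/C=C(/C)I)C=C | intermediate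
8 | 2-(bromomethyl)prop-2-enoic acid | C=C(CBr)C(=O)O | starting material
9 | (3R,4Z)-5-iodohexa-1,4-dien-3-yl 2-(bromomethyl)prop-2-enoate | C=C(CBr)C(=O)O[C@@H](/C=C(/C)I)C=C | intermediate
10 | (5R)-3-(bromomethyl)-5-[(1Z)-2-iodoprop-1-en-1-yl]furan-2(5H)-one | O=C1O[C@@H](/C=C(/C)I)C=C1CBr | intermediate
11 | 3-[(4-methoxybenzyl)oxy]propan-1-ol | COc1ccc(COCCCO)cc1 | starting material
12 | 3-[(4-methoxybenzyl)oxy]propanal | COc1ccc(COCCC=O)cc1 | intermediate
13 | ethyltriphenylphosphonium bromide | CC[P+](c1ccccc1)(c1ccccc1)c1ccccc1.[Br-] | starting material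
14 | ethylidenetriphenylphosphorane | CC=P(c1ccccc1)(c1ccccc1)c1ccccc1 | intermediate (not isolated)
15 | (1-iodoethyl)triphenylphosphonium iodide | CC(I)[P+](c1ccccc1)(c1ccccc1)c1ccccc1.[I-] | intermediate (not isolated)
16 | (1-iodoethylidene)triphenylphosphorane | CC(I)=P(c1ccccc1)(c1ccccc1)c1ccccc1 | intermediate (not isolated)
17 | 1-({[(3Z)-4-iodopent-3-en-1-yl]oxy}methyl)-4-methoxybenzene | COc1ccc(COCC/C=C(/C)I)cc1 | intermediate
18 | oxirane | C1CO1 | starting material
19 | {(2E)-5-[(4-methoxybenzyl)oxy]pent-2-en-2-yl}lithium (lithium cis to the chain, as the iodine of 17) | COc1ccc(COCC/C=C(/C)[Li])cc1 | intermediate (not isolated)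
20 | (3Z)-6-[(4-methoxybenzyl)oxy]-3-methylhex-3-en-1-ol | COc1ccc(COCC/C=C(/C)CCO)cc1 | intermediate
21 | (3Z)-6-[(4-methoxybenzyl)oxy]-3-methylhex-3-enal | COc1ccc(COCC/C=C(/C)CC=O)cc1 | intermediate
22 | dichloro({(5R)-5-[(1Z)-2-iodoprop-1-en-1-yl]-2-oxo-2,5-dihydrofuran-3-yl}methyl)chromium | O=C1O[C@@H](/C=C(/C)I)C=C1C[Cr](Cl)Cl | intermediate (not isolated)
23 | (4S,5R)-4-{(1R,3Z)-1-hydroxy-6-[(4-methoxybenzyl)oxy]-3-methylhex-3-en-1-yl}-5-[(1Z)-2-iodoprop-1-en-1-yl]-3-methylideneoxolan-2-one | C=C1C(=O)O[C@@H](/C=C(/C)I)[C@@H]1[C@H](O)C/C(C)=C\CCOCc1ccc(OC)cc1 | intermediate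
24 | (4S,5R)-4-{(1R)-1-hydroxy-2-[(2S,3R)-3-{2-[(4-methoxybenzyl)oxy]ethyl}-2-methyloxiran-2-yl]ethyl}-5-[(1Z)-2-iodoprop-1-en-1-yl]-3-methylideneoxolan-2-one | C=C1C(=O)O[C@@H](/C=C(/C)I)[C@@H]1[C@H](O)C[C@]2(C)O[C@@H]2CCOCc1ccc(OC)cc1 | intermediate
25 | 2-methylpropanoic anhydride (isobutyric anhydride) | CC(C)C(=O)OC(=O)C(C)C | starting material
26 | (1R)-1-{(2R,3S)-2-[(1Z)-2-iodoprop-1-en-1-yl]-4-methylidene-5-oxooxolan-3-yl}-2-[(2S,3R)-3-{2-[(4-methoxybenzyl)oxy]ethyl}-2-methyloxiran-2-yl]ethyl 2-methylpropanoate | C=C1C(=O)O[C@@H](/C=C(/C)I)[C@@H]1[C@H](OC(=O)C(C)C)C[C@]2(C)O[C@@H]2CCOCc1ccc(OC)cc1 | intermediate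
27 | (1R)-2-[(2S,3R)-3-(2-hydroxyethyl)-2-methyloxiran-2-yl]-1-{(2R,3S)-2-[(1Z)-2-iodoprop-1-en-1-yl]-4-methylidene-5-oxooxolan-3-yl}ethyl 2-methylpropanoate | C=C1C(=O)O[C@@H](/C=C(/C)I)[C@@H]1[C@H](OC(=O)C(C)C)C[C@]2(C)O[C@@H]2CCO | intermediate
28 | (1R)-1-{(2R,3S)-2-[(1Z)-2-iodoprop-1-en-1-yl]-4-methylidene-5-oxooxolan-3-yl}-2-[(2S,3R)-2-methyl-3-(2-oxoethyl)oxiran-2-yl]ethyl 2-methylpropanoate | C=C1C(=O)O[C@@H](/C=C(/C)I)[C@@H]1[C@H](OC(=O)C(C)C)C[C@]2(C)O[C@@H]2CC=O | intermediate
29 | alkenylchromium dichloride of 28 (CrCl2 group in place of iodine at C4, geometry retained) | C=C1C(=O)O[C@@H](/C=C(/C)[Cr](Cl)Cl)[C@@H]1[C@H](OC(=O)C(C)C)C[C@]2(C)O[C@@H]2CC=O | intermediate (not isolated)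
30 | CNP0261225.1, (1R,3S,4Z,6S,7S,8R,10S)-1,10-epoxy-3-hydroxy-8-(2-methylpropanoyloxy)germacra-4,11(13)-dien-12,6-olide | C=C1C(=O)O[C@H]2/C=C(/C)[C@@H](O)C[C@H]3O[C@@]3(C)C[C@@H](OC(=O)C(C)C)[C@H]12 | target

## Step count and least certain steps

Total: 16 steps. Longest linear sequence: 12 steps (steps 1–6, then 11–16); the chain fragment takes 4 steps (7–10).

**Step 16 (key step).** Closure of a ten-membered ring is slow, so intermolecular coupling or loss of the alkenyl metal by protonation may compete. The epoxy aldehyde may be lost by Lewis-acid-assisted opening of the epoxide before it cyclises. Facial selection at C3 rests on chain conformation alone and may be poor or go the wrong way. Fallback, setting out from 28: the closure is run as planned and the 3R alcohol F1 (alone or mixed with 30) is oxidised with buffered Dess–Martin periodinane to the ring enone F2. F2 is then reduced under Luche conditions (NaBH4, CeCl3·7H2O, MeOH, −78 °C). C3 is now set by hydride attack from the periphery of the ten-membered ring, a control element independent of the C–C bond formation. The route is rejoined at 30.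

**Step 11.** Leakage through a boat or open transition state would erode the configuration at C8. The β,γ-unsaturated aldehyde may isomerise into conjugation on the Lewis-acidic chromium. Enolisation at the γ-position of the butenolide would erode C6. Fallback, setting out from 10 and 21: if the (1S)-carbinol F3 predominates, a Mitsunobu reaction with 2-methylpropanoic acid (PPh3, DIAD) inverts C8 and installs the ester in one operation, giving the olefinic isobutyrate F4. The directing hydroxyl is then spent, so F4 is epoxidised under reagent control with the D-fructose-derived Shi ketone and KHSO5 (as 2KHSO5·KHSO4·K2SO4, K2CO3 buffer, 0 °C). By analogy with other trisubstituted olefins whose single olefinic hydrogen sits in the corresponding position, this ketone is expected to give the 1R,10S epoxide. The route is rejoined at 26.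

**Step 12.** Face selection may be weak if the chair-like transition state is poorly ordered. Turnover is slow for homoallylic alcohols, which leaves time for oxidation of the carbinol or for lactone migration. Fallback, setting out from 23: the alcohol is acylated first (25, DMAP, Et3N), which gives the olefinic isobutyrate F4 already described under step 11. F4 is then epoxidised with the same D-fructose-derived ketone and KHSO5, and the route is rejoined at 26. This fallback makes no compound beyond those listed (F0).

**Step 6.** Metathesis at the 1,1-disubstituted, electron-poor acrylate may be slow. The allylic bromide may degrade the catalyst, and ruthenium hydrides may move double bonds. Fallback, setting out from 7: the alcohol is esterified (DCC, DMAP) with 2-{[(tert-butyldimethylsilyl)oxy]methyl}prop-2-enoic acid to give the silyloxymethyl acrylate F5. Ring-closing metathesis then gives the silyloxymethyl butenolide F6, and HF·pyridine gives the hydroxymethyl butenolide F7. The bromide is made last by an Appel reaction (CBr4, PPh3), and the route is rejoined at 10.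

**Step 4.** Discrimination between the enantiomers may be incomplete for a carbinol flanked by two alkenyl groups. The titanium Lewis acid may cause slow allylic transposition of the bis-allylic alcohol. Fallback, setting out from 6: enzymatic acylation (Burkholderia cepacia lipase, vinyl acetate, tert-butyl methyl ether, rt) is expected, by the empirical size rule for lipases and secondary alcohols, to acylate the R enantiomer to the (3R)-acetate F8. F8 is separated from the unreacted alcohol and methanolysed (K2CO3, MeOH, 0 °C), and the route is rejoined at 7.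

## Further compounds

F1 | step 16 | (1R,3R,4Z,6S,7S,8R,10S)-1,10-epoxy-3-hydroxy-8-(2-methylpropanoyloxy)germacra-4,11(13)-dien-12,6-olide (C3 epimer of 30) | C=C1C(=O)O[C@H]2/C=C(/C)[C@H](O)C[C@H]3O[C@@]3(C)C[C@@H](OC(=O)C(C)C)[C@H]12
F2 | step 16 | (1R,4Z,6S,7S,8R,10S)-1,10-epoxy-8-(2-methylpropanoyloxy)-3-oxogermacra-4,11(13)-dien-12,6-olide | C=C1C(=O)O[C@H]2/C=C(/C)C(=O)C[C@H]3O[C@@]3(C)C[C@@H](OC(=O)C(C)C)[C@H]12
F3 | step 11 | (4S,5R)-4-{(1S,3Z)-1-hydroxy-6-[(4-methoxybenzyl)oxy]-3-methylhex-3-en-1-yl}-5-[(1Z)-2-iodoprop-1-en-1-yl]-3-methylideneoxolan-2-one (C8 epimer of 23) | C=C1C(=O)O[C@@H](/C=C(/C)I)[C@@H]1[C@@H](O)C/C(C)=C\CCOCc1ccc(OC)cc1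
F4 | step 11 | (1R,3Z)-1-{(2R,3S)-2-[(1Z)-2-iodoprop-1-en-1-yl]-4-methylidene-5-oxooxolan-3-yl}-6-[(4-methoxybenzyl)oxy]-3-methylhex-3-en-1-yl 2-methylpropanoate | C=C1C(=O)O[C@@H](/C=C(/C)I)[C@@H]1[C@H](OC(=O)C(C)C)C/C(C)=C\CCOCc1ccc(OC)cc1
F0 | step 12 | none | none
F5 | step 6 | (3R,4Z)-5-iodohexa-1,4-dien-3-yl 2-{[(tert-butyldimethylsilyl)oxy]methyl}prop-2-enoate | C=C(CO[Si](C)(C)C(C)(C)C)C(=O)O[C@@H](/C=C(/C)I)C=C
F6 | step 6 | (5R)-3-{[(tert-butyldimethylsilyl)oxy]methyl}-5-[(1Z)-2-iodoprop-1-en-1-yl]furan-2(5H)-one | O=C1O[C@@H](/C=C(/C)I)C=C1CO[Si](C)(C)C(C)(C)C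
F7 | step 6 | (5R)-3-(hydroxymethyl)-5-[(1Z)-2-iodoprop-1-en-1-yl]furan-2(5H)-one | O=C1O[C@@H](/C=C(/C)I)C=C1CO
F8 | step 4 | (3R,4Z)-5-iodohexa-1,4-dien-3-yl acetate | CC(=O)O[C@@H](/C=C(/C)I)C=C
A1 | alternative 1 | isoxazoline-bridged ten-membered carbocycle (product of the nitrile oxide cycloaddition) | C/C(=C/[C@@H]1OC(=O)C[C@H]1[C@H](OC(=O)C(C)C)C[C@](C)(O)[C@@H]2C3)C3=NO2
A2 | alternative 1 | open-chain C3 aldoxime with the vinyl group on the C10 carbinol | C/C(=C/[C@@H]1OC(=O)C[C@H]1[C@H](OC(=O)C(C)C)C[C@](C)(O)C=C)C=NO
A3 | alternative 2 | 3,6-endoperoxide with the Z C4=C5 olefin | COC(=O)C[C@@H]1[C@H]2OO[C@H](C(C)=C2)C[C@H]3O[C@@]3(C)C[C@H]1OC(=O)C(C)C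
A4 | alternative 2 | (3Z,5Z)-cyclodecadiene epoxy ester | COC(=O)C[C@@H]1/C=C\C(C)=C/C[C@H]2O[C@@]2(C)C[C@H]1OC(=O)C(C)C
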